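The isomer of the product forms from monomer in chains and returns to it, so you can follow this one exchange by its rate. Write U for monomer in chains, E for the isomer, both as shares of the charge, and s = U/(U + E).

| setting | ochre | amber | blue | alpha | zeta | eta |
|---|---|---|---|---|---|---|
| solid monomer | 5 mM | 5 mM | 10 mM | 5.0 mM | 5.0 mM | 5.0 mM |
| initiator | 12 µM | 50 µM | 25 µM | 25 µM | 25 µM | 25 µM |
| temperature | 95 °C | 106 °C | 95 °C | 90 °C | 110 °C |  |
| remark | run made earlier | run made earlier | run made earlier |  |  | at 90 °C until 2.5 min, from then on at 110 °C |
| time |  |  |  | 5.0 min | 5.0 min | 5.0 min |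

- ochre (time / min: monomer in chains / %, isomer of the product / %, solid monomer / %): 0.417: 4.1, 1.9, 65.9; 0.667: 4.6, 3.9, 55.2; 1.00: 4.3, 4.6, 48.5; 1.33: 4.7, 5.1, 45.0; 2.00: 4.5, 6.1, 42.3; 3.00: 4.6, 6.4, 41.9; 5.00: 4.9, 5.7, 40.9
- amber (time / min: monomer in chains / %, isomer of the product / %, solid monomer / %): 0.333: 3.3, 3.8, 70.1; 0.667: 3.2, 4.0, 54.6; 0.833: 3.0, 4.2, 51.4; 1.33: 3.9, 4.5, 45.3; 2.00: 4.1, 4.4, 43.5; 2.50: 3.8, 5.2, 43.4
- blue (time / min: monomer in chains / %, isomer of the product / %, solid monomer / %): 0.417: 2.9, 2.2, 82.8; 1.33: 2.9, 3.2, 70.9; 2.50: 3.2, 3.8, 69.5; 4.00: 2.9, 3.5, 69.2; 5.00: 3.2, 4.1, 68.8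

(readings scatter by 0.3 percentage points)

1. the best flask by share of monomer in chains in all that became monomer in chains or isomer of the product; "all alike" if 1.5 percentage points covers them all (alpha / zeta / eta / all alike)
2. share of monomer in chains in all that became monomer in chains or isomer of the product, alpha
3. share of monomer in chains in all that became monomer in chains or isomer of the product, zeta
4. share of monomer in chains in all that became monomer in chains or isomer of the product, eta

- as a solid, counted per litre of solution: solid monomer
- the numbers in the tables scatter by 0.3 percentage points (one standard deviation)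
- steps that have been proposed: initiator -> 2 initiating radical; free monomer + initiating radical -> growing radical + monomer in chains; free monomer + growing radical -> monomer in chains + growing radical; 2 growing radical -> dead chain; monomer in chains <-> isomer of the product; solid monomer <-> free monomer
- at the start none of the solid monomer is in solution

My own reckoning:

1. **Start.** Between its first two readings, the ochre run gains E at 0.0800 /min, as a fraction of the charge.

2. **Slowing.** Late in the ochre run, the reading K = E/U is 1.27, which puts s at balance (thermodynamic control) near 44.0%. Over that first interval, the ratio of back to forward rate reads 0.523, so the back step already cancels about half of the forward rate.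

3. **Constant.** Correcting for that cancellation gives λ, the rate at which the gap to balance closes: 6.89 /min for ochre. Alpha is colder, so I allow a factor 2 against it.

4. **Count.** Alpha gets 17.2 turnovers n, meaning the time given multiplied by that reduced λ. Each one shrinks the gap by a factor e, leaving 3.32 × 10⁻⁸ of it, with new chains left aside.

5. **Temperature.** The amber readings taken together give s = 44.9%. That is 0.90 percentage points from ochre, less than the margin. Yet 90 °C and 110 °C lie outside those two temperatures, so "all alike" is my call, but a thin one.

The forecast says all alike, with 43.9%, 45.2% and 45.2%, on the ground that “At 5 min every flask has equilibrated”.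

The flasks give all alike: 43.6%, 44.4% and 44.3%.

    initiator → 2 initiating radical (k = 0.0960 /s, Ea = 91.0 kJ/mol)
    free monomer + initiating radical → growing radical + monomer in chains (k = 1.40 × 10⁶ /M/s, Ea = 33.0 kJ/mol)
    free monomer + growing radical → monomer in chains + growing radical, rate k3*[growing radical]*[free monomer] (k = 34000 /M/s, Ea = 13.0 kJ/mol)
    2 growing radical → dead chain (k = 1.40 × 10⁶ /M/s, Ea = 22.0 kJ/mol)
    monomer in chains ⇌ isomer of the product (K = 1.30, k = 0.0340 /s, Ea = 102 kJ/mol, ΔH = −2.00 kJ/mol)
    solid monomer ⇌ free monomer, rate k6*(cs6 - [free monomer]) while solid is left; crystals form when [free monomer] > cs6 (solubility = 2.40 mM, k = 0.0430 /s)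
    (constants at 90 °C)

The undoing of the isomer holds this share up: without that step, alpha falls from 43.6% to 0.481%. Now use the count on a second flask, eta stopped at 80 s, still at 90 °C. Reckoned from the start with new chains left aside, it has 4.59 turnovers behind it, fewer than alpha's 17.2, and its s stands at 49.0%, against 43.6% for alpha at 5.0 min.

(The earlier runs and the new flask were generated by integration for an exercise; the scatter is artificial.)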